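**Plan**

1. Retrosynthesis: the two MOM ethers on O5 and O8 come off last. The quinone ring (C1, C2, C3, C4, C4a, C8a) is then cut at C1–C8a, C1–C2 and C3–C4 into an aryl(methoxy)carbene chromium complex (C4, C4a, C8a and the benzene ring), a terminal alkyne (C2, C3) and one CO ligand (C1), which is a Dötz benzannulation with oxidative work-up.
2. The enabling feature is the enedione C1(=O)–C2(R)=C3H–C4(=O) fused to a benzene ring that its 5,8-oxygens make symmetric. C2 and C3 are therefore equivalent sites, and either sense of alkyne insertion gives the same quinone.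
3. The alkyne is (1R)-1-ethynyl-2,2-dimethylcyclobutyl angelate. Its ester bond is cut next (lithium alkoxide plus angelic anhydride), so the hindered, isomerisable ester is made on the small alkynol and not on the finished quinone.
4. Forward order of rings: the cyclobutane is bought as 2,2-dimethylcyclobutanone, the benzene ring comes from hydroquinone, and the quinone ring is closed last; the methoxy group, the chromium and the MOM groups are then removed.
5. Stereochemistry: the only stereocentre comes from a Sharpless epoxidation (D-(−)-diethyl tartrate) of the (E)-cyclobutylidene ethanol. Base-induced opening of the derived epoxy chloride turns the spiro-epoxide carbon into the tertiary propargylic carbinol without breaking its C–O bond, and no later step touches it.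

Key step: step 9

Remark: 2,2-dimethylcyclobutanone and angelic anhydride are taken as catalogue chemicals, and the naphthazarin is treated as the tautomer drawn.

**Route**

Step 1
Reactants: 1 2,2-dimethylcyclobutan-1-one; 2 triethyl phosphonoacetate
Product: 3 ethyl (2E)-2-(2,2-dimethylcyclobutylidene)acetate
Conditions: NaH, THF, 0 °C to 60 °C; minor Z isomer removed by chromatography
Reagents that add atoms: none
Why: Horner–Wadsworth–Emmons olefination of a strained, electrophilic ketone, in which the ester should settle on the side of the ring CH2 and away from the gem-dimethyl carbon, so that the E isomer needed for the epoxidation should dominate.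

Step 2
Reactants: 3 ethyl (2E)-2-(2,2-dimethylcyclobutylidene)acetate
Product: 4 (2E)-2-(2,2-dimethylcyclobutylidene)ethan-1-ol
Conditions: DIBAL-H (2.2 equiv), CH2Cl2, −78 °C; aq. potassium sodium tartrate
Reagents that add atoms: none
Why: DIBAL-H reduction of an α,β-unsaturated ester should stop cleanly at the allylic alcohol at −78 °C without touching the alkene or its geometry.

Step 3
Reactants: 4 (2E)-2-(2,2-dimethylcyclobutylidene)ethan-1-ol
Product: 5 [(2R,3R)-4,4-dimethyl-1-oxaspiro[2.3]hexan-2-yl]methanol
Conditions: Ti(OiPr)4 (10 mol %), D-(−)-diethyl tartrate (12 mol %), t-BuOOH in isooctane, 4 Å molecular sieves, CH2Cl2, −20 °C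
Reagents that add atoms: tert-butyl hydroperoxide, CC(C)(C)OO
Why: Sharpless asymmetric epoxidation of an (E)-3,3-disubstituted allylic alcohol of the geraniol type, in which the titanium tartrate assembly with the unnatural D-(−)-tartrate should deliver oxygen to the alkene face that makes both new centres R, the spiro carbon being the future carbinol stereocentre of the target.

Step 4
Reactants: 5 [(2R,3R)-4,4-dimethyl-1-oxaspiro[2.3]hexan-2-yl]methanol
Product: 6 (2S,3R)-2-(chloromethyl)-4,4-dimethyl-1-oxaspiro[2.3]hexane
Conditions: PPh3, CCl4, NaHCO3, reflux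
Reagents that add atoms: carbon tetrachloride, ClC(Cl)(Cl)Cl
Why: Appel chlorination of the primary alcohol under buffered, non-acidic conditions should leave the acid-sensitive spiro-epoxide and both stereocentres untouched (the descriptor at C2 changes only because chlorine raises the priority of the side chain).

Step 5
Reactants: 6 (2S,3R)-2-(chloromethyl)-4,4-dimethyl-1-oxaspiro[2.3]hexane
Product: 8 (1R)-1-ethynyl-2,2-dimethylcyclobutan-1-ol, via lithium chlorovinyl alkoxide 7 (not isolated)
Conditions: n-BuLi (3.3 equiv), THF, −78 °C to −30 °C; then H2O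
Reagents that add atoms: none
Why: Base-induced fragmentation of a 2,3-epoxy chloride to a propargylic alcohol, in which deprotonation of the CH2Cl group opens the epoxide by β-elimination to alkoxide 7, a second dehydrochlorination gives the alkyne, and the configuration of the spiro carbon is carried unchanged into the tertiary carbinol because its C–O bond is never broken.

Step 6
Reactants: 8 (1R)-1-ethynyl-2,2-dimethylcyclobutan-1-ol; 9 angelic anhydride [(2Z)-2-methylbut-2-enoic anhydride]
Product: 11 (1R)-1-ethynyl-2,2-dimethylcyclobutyl (2Z)-2-methylbut-2-enoate, via lithium alkoxide 10 (not isolated)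
Conditions: LiN(SiMe3)2 (1.05 equiv), THF, −78 °C; then 9, −78 °C to 0 °C; H2O
Reagents that add atoms: none
Why: Acylation of a lithium alkoxide by an anhydride, in which the base removes the hydroxyl proton in preference to the alkynyl one, the slim alkyne leaves the tertiary alkoxide accessible, and acyl transfer at low temperature without a nucleophilic catalyst should keep the Z (angelate) geometry, the stereocentre not being involved.

Step 7
Reactants: 12 hydroquinone
Product: 13 1,4-bis(methoxymethoxy)benzene
Conditions: NaH, DMF, 0 °C; ClCH2OCH3, 0 °C to rt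
Reagents that add atoms: chloromethyl methyl ether, COCCl
Why: Williamson-type alkylation of the bis-phenoxide gives the bis-acetal, which later directs the lithiation and comes off under mild acid.

Step 8
Reactants: 13 1,4-bis(methoxymethoxy)benzene
Product: 16 pentacarbonyl{[2,5-bis(methoxymethoxy)phenyl](methoxy)methylidene}chromium (carbene complex of zerovalent chromium), via aryllithium 14 (not isolated), via lithium acylchromate 15 (not isolated)
Conditions: n-BuLi, THF, 0 °C; Cr(CO)6, THF, 0 °C to rt; then Me3OBF4, CH2Cl2/H2O, 0 °C
Reagents that add atoms: chromium hexacarbonyl, O=C=[Cr](=C=O)(=C=O)(=C=O)(=C=O)=C=O; trimethyloxonium tetrafluoroborate, C[O+](C)C.F[B-](F)(F)F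
Why: Fischer-type carbene synthesis, in which acetal-directed ortho-lithiation gives 14 (all four ring positions are equivalent), the aryllithium adds to a carbonyl ligand of Cr(CO)6 to give 15, and O-methylation by the oxonium salt gives the methoxycarbene complex.

Step 9
Reactants: 11 (1R)-1-ethynyl-2,2-dimethylcyclobutyl (2Z)-2-methylbut-2-enoate; 16 pentacarbonyl{[2,5-bis(methoxymethoxy)phenyl](methoxy)methylidene}chromium
Product: 18 2-[(1R)-2,2-dimethyl-1-{[(2Z)-2-methylbut-2-enoyl]oxy}cyclobutyl]-5,8-bis(methoxymethoxy)naphthalene-1,4-dione, via chromium-bound methoxynaphthol 17 (not isolated)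
Conditions: 16 (1.3 equiv), THF (0.05 M), 50 °C, argon; then (NH4)2Ce(NO3)6, MeCN/H2O, 0 °C
Reagents that add atoms: water, O
Why: Dötz benzannulation: thermal loss of one CO from 16 lets the alkyne insert into the Cr=C bond to a vinylcarbene, CO insertion gives a chromium-bound aryl(vinyl)ketene, and 6π-electrocyclisation onto C6 of the aryl group (its only free ortho position) followed by enolisation gives the Cr(CO)3-bound 4-methoxy-1-naphthol 17, which (NH4)2Ce(NO3)6 frees from the metal and converts into the 1,4-quinone by oxidative demethylation with water as the oxygen source. The closest known reaction type is the benzannulation of aryl(methoxy)carbene chromium complexes with terminal alkynes, tert-alkyl and propargyl-oxygenated ones included, followed by oxidative work-up to 2-substituted 1,4-naphthoquinones. The one ring is closed in a [3+2+1] sense from C4, C4a and C8a of the carbene complex, C2 and C3 of the alkyne and C1 of a carbonyl ligand, the last bond (C1–C8a) by the electrocyclisation. No stereocentre is formed, and the quaternary carbinol centre of 11 is a spectator whose four bonds are not involved. The selectivity needed is for the phenol pathway over indene, furan or cyclobutenone formation and over cyclopropanation of the angelate; chromium, the methoxy group, THF and a moderate temperature should favour the phenol, and the electron-poor, trisubstituted ester alkene, held away by the s-trans ester, should not compete. Regiochemistry of insertion is immaterial because the 5,8-bis(methoxymethoxy) ring is symmetric, and the moderate temperature with immediate oxidation should keep the tertiary benzylic ester from ionising while it sits ortho to the free naphthol.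

Step 10
Reactants: 18 2-[(1R)-2,2-dimethyl-1-{[(2Z)-2-methylbut-2-enoyl]oxy}cyclobutyl]-5,8-bis(methoxymethoxy)naphthalene-1,4-dione
Product: 19 (1R)-1-(5,8-dihydroxy-1,4-dioxo-1,4-dihydronaphthalen-2-yl)-2,2-dimethylcyclobutyl (2Z)-2-methylbut-2-enoate
Conditions: CF3CO2H, CH2Cl2, 0 °C; aqueous work-up
Reagents that add atoms: none
Why: Acid-catalysed cleavage of the aryl methoxymethyl acetals, assisted by the peri quinone carbonyls, should free the naphthazarin while the ester survives, because ionisation at a carbon flanked by a quinone is strongly disfavoured and CF3CO2H at 0 °C should not isomerise the angelate; the stereocentre is untouched.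

**Compound list**

1 | 2,2-dimethylcyclobutan-1-one | CC1(C)CCC1=O | starting material
2 | triethyl phosphonoacetate | CCOC(=O)CP(=O)(OCC)OCC | starting material
3 | ethyl (2E)-2-(2,2-dimethylcyclobutylidene)acetate | CCOC(=O)/C=C1\CCC1(C)C | intermediate
4 | (2E)-2-(2,2-dimethylcyclobutylidene)ethan-1-ol | OC/C=C1\CCC1(C)C | intermediate
5 | [(2R,3R)-4,4-dimethyl-1-oxaspiro[2.3]hexan-2-yl]methanol | OC[C@H]1O[C@@]12CCC2(C)C | intermediate
6 | (2S,3R)-2-(chloromethyl)-4,4-dimethyl-1-oxaspiro[2.3]hexane | ClC[C@H]1O[C@@]12CCC2(C)C | intermediate
7 | lithium (1S)-1-(2-chloroethenyl)-2,2-dimethylcyclobutan-1-olate (same spatial arrangement as 8; alkene geometry not defined, both isomers converge) | [Li]O[C@]1(C=CCl)CCC1(C)C | intermediate (not isolated)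
8 | (1R)-1-ethynyl-2,2-dimethylcyclobutan-1-ol | O[C@]1(C#C)CCC1(C)C | intermediate
9 | angelic anhydride, (2Z)-2-methylbut-2-enoic anhydride | C/C=C(/C)C(=O)OC(=O)/C(C)=C\C | starting material
10 | lithium (1R)-1-ethynyl-2,2-dimethylcyclobutan-1-olate | [Li]O[C@]1(C#C)CCC1(C)C | intermediate (not isolated)
11 | (1R)-1-ethynyl-2,2-dimethylcyclobutyl (2Z)-2-methylbut-2-enoate | C/C=C(/C)C(=O)O[C@]1(C#C)CCC1(C)C | intermediate
12 | hydroquinone | Oc1ccc(O)cc1 | starting material
13 | 1,4-bis(methoxymethoxy)benzene | COCOc1ccc(OCOC)cc1 | intermediate
14 | [2,5-bis(methoxymethoxy)phenyl]lithium | [Li]c1cc(OCOC)ccc1OCOC | intermediate (not isolated)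
15 | lithium pentacarbonyl{[2,5-bis(methoxymethoxy)phenyl](oxido)methylidene}chromate | [Li+].[O-]C(=[Cr](=C=O)(=C=O)(=C=O)(=C=O)=C=O)c1cc(OCOC)ccc1OCOC | intermediate (not isolated)
16 | pentacarbonyl{[2,5-bis(methoxymethoxy)phenyl](methoxy)methylidene}chromium | COC(=[Cr](=C=O)(=C=O)(=C=O)(=C=O)=C=O)c1cc(OCOC)ccc1OCOC | intermediate
17 | tricarbonylchromium η6 complex of (1R)-1-[1-hydroxy-4-methoxy-5,8-bis(methoxymethoxy)naphthalen-2-yl]-2,2-dimethylcyclobutyl (2Z)-2-methylbut-2-enoate (written as ligand and Cr(CO)3 fragment) | C/C=C(/C)C(=O)O[C@]1(c2cc(OC)c3c(OCOC)ccc(OCOC)c3c2O)CCC1(C)C.O=C=[Cr](=C=O)=C=O | intermediate (not isolated)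
18 | 2-[(1R)-2,2-dimethyl-1-{[(2Z)-2-methylbut-2-enoyl]oxy}cyclobutyl]-5,8-bis(methoxymethoxy)naphthalene-1,4-dione | C/C=C(/C)C(=O)O[C@]1(C2=CC(=O)c3c(OCOC)ccc(OCOC)c3C2=O)CCC1(C)C | intermediate
19 | (1R)-1-(5,8-dihydroxy-1,4-dioxo-1,4-dihydronaphthalen-2-yl)-2,2-dimethylcyclobutyl (2Z)-2-methylbut-2-enoate | C/C=C(/C)C(=O)O[C@]1(C2=CC(=O)c3c(O)ccc(O)c3C2=O)CCC1(C)C | target

**Step count and risks**

Total: 10 steps. Longest linear sequence: 8 steps (steps 1–6, 9 and 10).

Steps most likely to fail:

- Step 9. The tertiary angelate may be lost at the electron-rich, chromium-bound naphthol stage (ionisation, ortho-quinone methide formation or acyl shift to the neighbouring phenol), or the very bulky alkyne may divert the vinylcarbene from CO insertion. Fallback, with the ester introduced after the ring is closed: from 8, silylation (Et3SiOSO2CF3, 2,6-lutidine, CH2Cl2) gives triethyl{[(1R)-1-ethynyl-2,2-dimethylcyclobutyl]oxy}silane F1, a propargyl silyl ether of the class with the closest benzannulation precedent. Benzannulation of F1 with 16 and the same oxidative work-up should give 2-[(1R)-2,2-dimethyl-1-(triethylsilyloxy)cyclobutyl]-5,8-bis(methoxymethoxy)naphthalene-1,4-dione F2. HF·pyridine in THF should then give 2-[(1R)-1-hydroxy-2,2-dimethylcyclobutyl]-5,8-bis(methoxymethoxy)naphthalene-1,4-dione F3. Acylation of F3 with 9 under Sc(OTf)3 catalysis (MeCN, −20 °C), where the carbinol carbon next to the quinone cannot ionise, comes back to the route at 18.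

- Step 6. Acyl transfer to the hindered tertiary alkoxide may be slow, and the angelate may isomerise to the E (tiglate) geometry by addition–elimination or deprotonation during acylation. Fallback, which builds the Z alkene after the ester bond: from 8, DCC-mediated esterification with 2-[bis(2,2,2-trifluoroethoxy)phosphoryl]propanoic acid (through the phosphonoketene, which acylates tertiary alcohols) gives (1R)-1-ethynyl-2,2-dimethylcyclobutyl 2-[bis(2,2,2-trifluoroethoxy)phosphoryl]propanoate F4 as a mixture of epimers at the phosphonate carbon. Still–Gennari olefination of F4 with acetaldehyde (KN(SiMe3)2, 18-crown-6, THF, −78 °C) should be Z-selective and comes back to the route at 11.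

- Step 5. Butyllithium may attack the strained spiro-epoxide, or the ring may enlarge, in competition with the deprotonation–fragmentation. Fallback, which sets the stereocentre by addition to the ketone and bypasses steps 1–5: from 1, catalytic enantioselective alkynylation with ethynyltrimethylsilane (Me2Zn and the enantiomer of N,N'-bis(3,5-di-tert-butylsalicylidene)-1,2-cyclohexanediamine that delivers the R alcohol, toluene, rt) gives (1R)-2,2-dimethyl-1-[(trimethylsilyl)ethynyl]cyclobutan-1-ol F5. Its enantiomeric purity would be raised on a chiral stationary phase if needed. Desilylation of F5 (K2CO3, MeOH) comes back to the route at 8.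

**Further compounds**

F1 | step 9 | triethyl{[(1R)-1-ethynyl-2,2-dimethylcyclobutyl]oxy}silane | CC[Si](CC)(CC)O[C@]1(C#C)CCC1(C)C
F2 | step 9 | 2-[(1R)-2,2-dimethyl-1-(triethylsilyloxy)cyclobutyl]-5,8-bis(methoxymethoxy)naphthalene-1,4-dione | CC[Si](CC)(CC)O[C@]1(C2=CC(=O)c3c(OCOC)ccc(OCOC)c3C2=O)CCC1(C)C
F3 | step 9 | 2-[(1R)-1-hydroxy-2,2-dimethylcyclobutyl]-5,8-bis(methoxymethoxy)naphthalene-1,4-dione | O[C@]1(C2=CC(=O)c3c(OCOC)ccc(OCOC)c3C2=O)CCC1(C)C
F4 | step 6 | (1R)-1-ethynyl-2,2-dimethylcyclobutyl 2-[bis(2,2,2-trifluoroethoxy)phosphoryl]propanoate | CC(C(=O)O[C@]1(C#C)CCC1(C)C)P(=O)(OCC(F)(F)F)OCC(F)(F)F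
F5 | step 5 | (1R)-2,2-dimethyl-1-[(trimethylsilyl)ethynyl]cyclobutan-1-ol | C[Si](C)(C)C#C[C@@]1(O)CCC1(C)C
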